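**Strategy**

The benzene ring of the target (C1 CO2H, C2 OH, C3 H, C4 OH, C5 CH3, C6 13-methyltetradecyl) is cut at C5–C6 and C3–C4. A benzyl 2-alkylidene-acetoacetate then supplies C3, C2, C1, C6 and the side chain, and S-tert-butyl propanethioate supplies C4, C5 and the ring methyl. In one operation the thioester enolate adds to the alkylidene carbon (C5–C6) and the acetyl methyl is acylated by the thioester (C3–C4); this exploits the 1,3-relationship of the oxygens at C2 and C4 and closes the six-membered ring with every substituent in place. Iodine-catalysed dehydrogenation and hydrogenolysis of the benzyl ester complete the achiral acid.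

Key step: step 5

**Remarks on the chemistry**

- Assumption: the target has no stereocentre and no stereogenic double bond, so there is no enantiomer to select. The three sp3 ring centres that arise in step 5 are removed in step 6.
- The ring numbering of the target (C1 carries the carboxyl carbon) is used for the cyclohexanedione and the benzoates throughout.
- The C1 ester is carried as a benzyl ester, not a methyl ester. A 2,4-dihydroxybenzoate flanked by OH and alkyl is saponified only under forcing conditions, and under these the resorcylic acid loses CO2. The benzyl ester is removed by hydrogenolysis at room temperature.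
- The ring closure in step 5 is run with an equilibrating alkoxide, not with a second charge of amide base; the reason is given in step 5.
- 12-Bromododecan-1-ol is used rather than 12-bromododecanoic acid, which saves a reduction step.

**Route**

Step 1
Reactants: 1 12-bromododecan-1-ol; 2 isobutylmagnesium bromide
Product: 3 14-methylpentadecan-1-ol
Conditions: 2 (2.5 equiv), Li2CuCl4 (3 mol %), THF, −20 °C → rt; aq. NH4Cl
Reagents that add atoms: none
Why: Copper-catalysed alkyl–alkyl cross-coupling of a primary bromide with a primary Grignard reagent, in which the first equivalent of 2 converts the hydroxyl group into an inert magnesium alkoxide so that no protection is needed.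

Step 2
Reactants: 3 14-methylpentadecan-1-ol
Product: 4 14-methylpentadecanal
Conditions: TEMPO (10 mol %), PhI(OAc)2 (1.1 equiv), CH2Cl2, rt
Reagents that add atoms: none
Why: The oxoammonium-mediated (TEMPO/PhI(OAc)2) oxidation of an unhindered primary alcohol should stop at the aldehyde, and the saturated chain offers no other reactive site.

Step 3
Reactants: 5 propionyl chloride; 6 2-methylpropane-2-thiol
Product: 7 S-tert-butyl propanethioate
Conditions: pyridine (1.1 equiv), CH2Cl2, 0 °C → rt; distillation
Reagents that add atoms: none
Why: S-Acylation of the thiol by the acid chloride with pyridine as acid acceptor is a standard thioester synthesis.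

Step 4
Reactants: 4 14-methylpentadecanal; 8 benzyl acetoacetate
Product: 9 benzyl 2-acetyl-16-methylheptadec-2-enoate (E/Z mixture)
Conditions: piperidine (10 mol %), AcOH (10 mol %), 4 Å MS, CH2Cl2, 0 °C → rt
Reagents that add atoms: none
Why: Knoevenagel condensation under piperidinium acetate catalysis, where low temperature, removal of water and a slight excess of aldehyde should hold back a second acetoacetate addition and double-bond migration; the E/Z ratio is irrelevant because both isomers converge in step 5.

Step 5
Reactants: 7 S-tert-butyl propanethioate; 9 benzyl 2-acetyl-16-methylheptadec-2-enoate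
Product: 12 benzyl 5-methyl-6-(13-methyltetradecyl)-2,4-dioxocyclohexane-1-carboxylate, via thioester lithium enolate 10 (not isolated), via Michael adduct lithium enolate 11 (not isolated)
Conditions: 7 (1.1 equiv), LDA (1.05 equiv), THF, −78 °C; then 9, −78 → −40 °C; then t-BuOK (1.5 equiv), t-BuOH, −40 → 50 °C; 1 M HCl, 0 °C
Reagents that add atoms: none
Why: Enolate 10 adds to the β-carbon of the doubly activated alkene of 9 (Michael addition of a thioester enolate to an alkylidene 1,3-dicarbonyl compound) and forms C5–C6 together with the chelated acetoacetate enolate 11. With tert-butoxide in tert-butanol all C–H acids exchange reversibly, so the small share of 11 that is deprotonated at the acetyl methyl attacks the thioester carbonyl, expels tert-butylthiolate and forms C3–C4; this is the intramolecular Claisen (Dieckmann) closure known from the cyclisation of acetoacetate Michael adducts to dihydroresorcylates, here with a better acyl donor. The ring closes in the 6-(enolendo)-exo-trig mode. An equilibrating base is chosen over a second charge of LDA because the C5–H next to the thioester is more acidic than the acetyl methyl of an existing enolate, and irreversible deprotonation there would turn the electrophile into an unreactive enolate; under exchange only the closure is irreversible, since the 1,3-dione is deprotonated as it forms. The step needs 1,4- over 1,2-addition and C- over O-acylation: the two acceptor groups and the reversibility of aldol addition to the acetyl group secure the first, and the second follows because C1 or C5 could only close four-membered rings while an O-acylated enol lactone is reopened by thiolate. C1, C5 and C6 become stereocentres without control (C1 epimerises through its enol), and the diastereomer and tautomer mixture is carried on because all three become sp2 in step 6.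

Step 6
Reactants: 12 benzyl 5-methyl-6-(13-methyltetradecyl)-2,4-dioxocyclohexane-1-carboxylate
Product: 13 benzyl 2,4-dihydroxy-5-methyl-6-(13-methyltetradecyl)benzoate
Conditions: I2 (20 mol %), DMSO, 80 °C, N2; aq. Na2S2O3; chromatography
Reagents that add atoms: none
Why: Iodine-catalysed dehydrogenative aromatisation (α-iodination of the enolised dione, loss of HI, tautomerisation) with DMSO as terminal oxidant, chosen over iodine in methanol, which would give aryl methyl ethers; the low stationary HI concentration should leave the benzyl ester intact.

Step 7
Reactants: 13 benzyl 2,4-dihydroxy-5-methyl-6-(13-methyltetradecyl)benzoate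
Product: 14 2,4-dihydroxy-5-methyl-6-(13-methyltetradecyl)benzoic acid
Conditions: H2 (1 atm), 10% Pd/C, EtOAc, rt
Reagents that add atoms: none
Why: Hydrogenolysis of the benzyl ester under neutral conditions at room temperature should release the acid without the heat, acid or base that decarboxylate 2,4-dihydroxy-6-alkylbenzoic acids.

**Compound list**

1 | 12-bromododecan-1-ol | OCCCCCCCCCCCCBr | starting material
2 | isobutylmagnesium bromide | CC(C)C[Mg]Br | starting material
3 | 14-methylpentadecan-1-ol | OCCCCCCCCCCCCCC(C)C | intermediate
4 | 14-methylpentadecanal | O=CCCCCCCCCCCCCC(C)C | intermediate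
5 | propionyl chloride | CCC(=O)Cl | starting material
6 | 2-methylpropane-2-thiol | CC(C)(C)S | starting material
7 | S-tert-butyl propanethioate | CCC(=O)SC(C)(C)C | intermediate
8 | benzyl acetoacetate (benzyl 3-oxobutanoate) | CC(=O)CC(=O)OCc1ccccc1 | starting material
9 | benzyl 2-acetyl-16-methylheptadec-2-enoate (E/Z mixture) | CC(=O)C(=CCCCCCCCCCCCCC(C)C)C(=O)OCc1ccccc1 | intermediate
10 | lithium enolate of S-tert-butyl propanethioate (E/Z not specified) | [Li+].CC=C([O-])SC(C)(C)C | intermediate (not isolated)
11 | lithium enolate of benzyl 2-acetyl-3-[1-(tert-butylsulfanyl)-1-oxopropan-2-yl]-16-methylheptadecanoate (diastereomer mixture) | [Li+].CC([O-])=C(C(=O)OCc1ccccc1)C(CCCCCCCCCCCCC(C)C)C(C)C(=O)SC(C)(C)C | intermediate (not isolated)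
12 | benzyl 5-methyl-6-(13-methyltetradecyl)-2,4-dioxocyclohexane-1-carboxylate (diastereomer and tautomer mixture) | O=C(OCc1ccccc1)C1C(=O)CC(=O)C(C)C1CCCCCCCCCCCCC(C)C | intermediate
13 | benzyl 2,4-dihydroxy-5-methyl-6-(13-methyltetradecyl)benzoate | Cc1c(O)cc(O)c(C(=O)OCc2ccccc2)c1CCCCCCCCCCCCC(C)C | intermediate
14 | 2,4-dihydroxy-5-methyl-6-(13-methyltetradecyl)benzoic acid (IUPAC: 4,6-dihydroxy-3-methyl-2-(13-methyltetradecyl)benzoic acid; achiral) | Cc1c(O)cc(O)c(C(=O)O)c1CCCCCCCCCCCCC(C)C | target

**Step count**

Total step count: 7. Longest linear sequence: 6 steps (1, 2, 4, 5, 6, 7); step 3 is a one-step branch.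

**Steps most likely to fail**

Step 5. Proton transfer from the acidic allylic position of 9 to the basic enolate could compete with conjugate addition. In the second stage, acyl transfer to the enolate oxygen or to tert-butoxide, or loss of the thioester through its own enolate, could stop the sequence short of the ring. The fallback builds the same cyclohexanedione by a malonate annulation and sets out from 4. Wittig olefination of 4 with 3-(triphenylphosphoranylidene)butan-2-one in refluxing toluene should give (E)-3,17-dimethyloctadec-3-en-2-one F1. Michael addition of dibenzyl malonate to F1 and Claisen closure of the methyl ketone onto a malonate ester in the same flask (t-BuOK, t-BuOH/THF, reflux; then HCl) comes back to the route at 12. This reserve forms C1–C6 and C2–C3 instead of the bonds of the key step.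

Step 6. Halogenation at the electron-rich C3 of the newly formed resorcylate could consume the iodine catalyst, and acid-promoted loss of the benzyl group at 80 °C would be followed by decarboxylation. The fallback sets out from 12 and makes the halogenation deliberate. Bromine (2.1 equiv) with NaOAc in AcOH at room temperature (bromination and dehydrobromination of the dione) should give benzyl 3-bromo-2,4-dihydroxy-5-methyl-6-(13-methyltetradecyl)benzoate F2. Hydrogenation of F2 over Pd/C with NaOAc in EtOAc/MeOH removes the ring bromine and the benzyl group together and comes back to the route at 14.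

Step 4. Conjugate addition of a second acetoacetate to the product, migration of the double bond out of conjugation and aldol self-condensation of the aldehyde could erode the condensation. The fallback sets out from 3 and avoids the aldehyde. Appel bromination (CBr4, PPh3, CH2Cl2) should give 1-bromo-14-methylpentadecane F3. Alkylation of the sodium enolate of 8 with F3 (NaH, cat. NaI, THF/DMF, 60 °C) gives benzyl 2-acetyl-16-methylheptadecanoate F4. Selenenylation of F4 (NaH, then PhSeCl, THF, 0 °C) gives benzyl 2-acetyl-16-methyl-2-(phenylselanyl)heptadecanoate F5. Oxidation of F5 with H2O2 (CH2Cl2, 0 °C → rt) and syn-elimination of the selenoxide, which can only run toward C3, comes back to the route at 9.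

**Further compounds**

F1 | step 5 | (E)-3,17-dimethyloctadec-3-en-2-one | CC(=O)/C(C)=C/CCCCCCCCCCCCC(C)C
F2 | step 6 | benzyl 3-bromo-2,4-dihydroxy-5-methyl-6-(13-methyltetradecyl)benzoate | Cc1c(O)c(Br)c(O)c(C(=O)OCc2ccccc2)c1CCCCCCCCCCCCC(C)C
F3 | step 4 | 1-bromo-14-methylpentadecane | BrCCCCCCCCCCCCCC(C)C
F4 | step 4 | benzyl 2-acetyl-16-methylheptadecanoate | CC(=O)C(CCCCCCCCCCCCCC(C)C)C(=O)OCc1ccccc1
F5 | step 4 | benzyl 2-acetyl-16-methyl-2-(phenylselanyl)heptadecanoate | CC(=O)C([Se]c1ccccc1)(CCCCCCCCCCCCCC(C)C)C(=O)OCc1ccccc1
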